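The butenolide ring (O1, C2=O, C3–Me, C4–OCOR, C5=C20) is closed last, between C2 and C3, by a carbonate Dieckmann condensation. The precursor is an acyclic (E)-enol 4-nitrophenyl carbonate of a 1,2-diketone: C2 already sits on the enol oxygen O1, and C3 is the α-carbon of the C4 ethyl ketone. Because the O1–C5 and O1–C2 bonds are never broken, the contra-thermodynamic (E)-geometry of C5=C20, set earlier by E(O)-selective enolisation of a propynyl ketone, passes unchanged into the ring. The tetronate formed is O-palmitoylated in the same flask. The chain derives from farnesyl chloride; C18 is set by Ru–BINAP hydrogenation.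

Key step: step 10

Remarks on the chemistry:
- Numbering: ring atoms are O1, C2(=O), C3(Me), C4(O-acyl), C5; the exocyclic carbon is C20 and the stereocentre is C18.
- The target is the (E)-alkylidene isomer (chain cis to C4, trans to O1) with (S)-C18. Aldol–dehydration and alkyne-lactonisation logic, which favour the (Z)-isomer, are therefore not used.
- Assumption: 3-(chloromethyl)furan is not reliably purchasable and is made in step 1.
- Assumption: the sense of induction in step 4 is assigned by analogy with geraniol and should be verified before proceeding.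

Step 1
Reactants: 1 furan-3-ylmethanol
Product: 2 3-(chloromethyl)furan
Conditions: SOCl2, pyridine, Et2O, 0 °C
Reagents that add atoms: thionyl chloride, O=S(Cl)Cl
Why: Chlorodehydroxylation of a primary alcohol through the chlorosulfite; pyridine buffers HCl so the acid-sensitive furan should survive, and the labile chloride is used at once.

Step 2
Reactants: 2 3-(chloromethyl)furan; 3 (2E,6E)-farnesyl chloride
Product: 5 ambliofuran, via (furan-3-ylmethyl)magnesium chloride 4 (not isolated)
Conditions: Mg, THF, 0 °C; then 3, Li2CuCl4 (cat.), THF, −10 °C → rt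
Reagents that add atoms: none
Why: Copper-catalysed (Kochi-type) Grignard cross-coupling with a primary allylic chloride should be SN2 (α) selective, as in dendrolasin-type furanoterpene syntheses, so both (E)-trisubstituted alkenes are carried over unchanged.

Step 3
Reactants: 5 ambliofuran
Product: 6 (2E,6E,10E)-13-(furan-3-yl)-2,6,10-trimethyltrideca-2,6,10-trien-1-ol
Conditions: SeO2 (cat.), t-BuOOH, salicylic acid (cat.), CH2Cl2, 0 °C → rt, partial conversion
Reagents that add atoms: tert-butyl hydroperoxide, CC(C)(C)OO
Why: Catalytic SeO2 allylic oxidation (ene reaction then [2,3]-shift) should attack the terminal isopropylidene at its (E)-methyl group, as in ω-hydroxylation of polyprenyl chains, giving the (E)-allylic alcohol; stopping early and recycling 5 limits internal attack and over-oxidation.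

Step 4
Reactants: 6 (2E,6E,10E)-13-(furan-3-yl)-2,6,10-trimethyltrideca-2,6,10-trien-1-ol
Product: 7 (2S,6E,10E)-13-(furan-3-yl)-2,6,10-trimethyltrideca-6,10-dien-1-ol
Conditions: H2 (50–100 atm), Ru(OAc)2[(S)-BINAP] (cat.), MeOH, rt
Reagents that add atoms: none
Why: Hydroxyl-directed Noyori asymmetric hydrogenation should reduce only the allylic-alcohol alkene (isolated trisubstituted alkenes and the furan are not substrates) and sets C18 by ligand-controlled facial delivery of H2; the (S)-BINAP complex is proposed by analogy with geraniol, and the ligand enantiomer that gives the (2S)-alcohol is the one used.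

Step 5
Reactants: 7 (2S,6E,10E)-13-(furan-3-yl)-2,6,10-trimethyltrideca-6,10-dien-1-ol
Product: 8 3-[(3E,7E,12S)-13-bromo-4,8,12-trimethyltrideca-3,7-dien-1-yl]furan
Conditions: CBr4, PPh3, CH2Cl2, 0 °C
Reagents that add atoms: carbon tetrabromide, BrC(Br)(Br)Br
Why: Appel bromination is an SN2 displacement at the primary carbon under neutral conditions, so the adjacent stereocentre, the alkenes and the furan should be untouched.

Step 6
Reactants: 9 but-2-ynoic acid; 10 N,O-dimethylhydroxylamine hydrochloride
Product: 12 N-methoxy-N-methylbut-2-ynamide, via 1-(but-2-ynoyl)imidazole 11 (not isolated)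
Conditions: CDI, CH2Cl2, 0 °C → rt; then 10, rt
Reagents that add atoms: none
Why: Standard CDI-mediated Weinreb amide formation through the acyl imidazole; the imidazole released serves as the only base, so conjugate addition to the ynoyl unit is not expected.

Step 7
Reactants: 8 3-[(3E,7E,12S)-13-bromo-4,8,12-trimethyltrideca-3,7-dien-1-yl]furan; 12 N-methoxy-N-methylbut-2-ynamide
Product: 14 (6S,10E,14E)-17-(furan-3-yl)-6,10,14-trimethylheptadeca-10,14-dien-2-yn-4-one, via alkylmagnesium bromide 13 (not isolated)
Conditions: Mg, THF, rt → 40 °C; then 12, THF, −78 → 0 °C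
Reagents that add atoms: none
Why: Weinreb ketone synthesis: the chelated tetrahedral adduct blocks over-addition and releases the ynone on work-up, and copper-free Grignard reagents should add 1,2 to alkynyl Weinreb amides at low temperature.

Step 8
Reactants: 14 (6S,10E,14E)-17-(furan-3-yl)-6,10,14-trimethylheptadeca-10,14-dien-2-yn-4-one; 15 4-nitrophenyl chloroformate
Product: 17 (4E,6S,10E,14E)-17-(furan-3-yl)-6,10,14-trimethylheptadeca-4,10,14-trien-2-yn-4-yl 4-nitrophenyl carbonate, via lithium (E)-enolate 16 (not isolated)
Conditions: LiHMDS, Et3N, toluene, −78 °C; then cannulate into 15, THF, −78 °C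
Reagents that add atoms: none
Why: Kinetic amide-base enolisation through the closed (Ireland-type) transition state should give the E(O)-enolate, because the linear propynyl group is the smallest possible carbonyl substituent and tolerates the chain cis to it (LiHMDS/Et3N is an E-selective medium); enolate O-acylation by the hard chloroformate then fixes C5=C20 as (E) with retention.

Step 9
Reactants: 17 (4E,6S,10E,14E)-17-(furan-3-yl)-6,10,14-trimethylheptadeca-4,10,14-trien-2-yn-4-yl 4-nitrophenyl carbonate
Product: 18 (4E,6S,10E,14E)-17-(furan-3-yl)-6,10,14-trimethyl-3-oxoheptadeca-4,10,14-trien-4-yl 4-nitrophenyl carbonate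
Conditions: [(IPr)Au(NCMe)]SbF6 (cat.), 1,4-dioxane/H2O, 50–60 °C
Reagents that add atoms: water, O
Why: Gold(I)-catalysed Markovnikov hydration of the 1,3-enyne should deliver water to the alkyne carbon attached to the alkene (C4), where charge is allylically stabilised, as in Rupe-type enyne hydration; 5-exo participation by the carbonate carbonyl would force gold against the cis chain and is expected to be shut off in the (E)-isomer, and the neutral medium should preserve the aryl carbonate, enol geometry and furan.

Step 10
Reactants: 18 (4E,6S,10E,14E)-17-(furan-3-yl)-6,10,14-trimethyl-3-oxoheptadeca-4,10,14-trien-4-yl 4-nitrophenyl carbonate; 19 hexadecanoyl chloride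
Product: 22 (2E)-2-[(2S,6E,10E)-13-(furan-3-yl)-2,6,10-trimethyltrideca-6,10-dien-1-ylidene]-4-methyl-5-oxo-2,5-dihydrofuran-3-yl hexadecanoate (target CNP0269639.1), via lithium ketone enolate 20 (not isolated), via lithium tetronate 21 (not isolated)
Conditions: LiHMDS (1.05 equiv), THF, −78 → −20 °C; then 19, −78 → 0 °C
Reagents that add atoms: none
Why: Kinetic α′-deprotonation of the ethyl ketone gives the C3 enolate, which adds to the carbonate carbonyl C2; loss of 4-nitrophenoxide from the tetrahedral intermediate gives the 2,4-dione, which is deprotonated to the tetronate. This is a carbonate Dieckmann (intramolecular Claisen) condensation, the reaction type by which α-ketol carbonates give tetronic acids, and the five-membered lactone closes in the 5-(enolendo)-exo-trig mode familiar from Lacey–Dieckmann tetronate and tetramate closures. No stereocentre is formed: C18 is remote, and the (E)-C5=C20 geometry is conserved because O1 stays bonded to C5 and C2, which requires a leaving group (4-nitrophenoxide) better than the enol oxygen. The step needs α′- over γ-(C18–H) deprotonation, which the hindered base at −78 °C should secure. It also needs C- over O-acylation: O-attack would give a 4,5-bis(alkylidene)-1,3-dioxolan-2-one in which the cis chain clashes with the ethylidene terminus, and it is reversible whereas C-acylation is not. The tetronate is then acylated on O4 (C3 is blocked by methyl) by 19 without added amine, so the acid- and nucleophile-sensitive (E)-tetronic acid is never isolated.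

Compound list
1 | furan-3-ylmethanol | OCc1ccoc1 | starting material
2 | 3-(chloromethyl)furan | ClCc1ccoc1 | intermediate
3 | (2E,6E)-farnesyl chloride, (2E,6E)-1-chloro-3,7,11-trimethyldodeca-2,6,10-triene | CC(C)=CCC/C(C)=C/CC/C(C)=C/CCl | starting material
4 | (furan-3-ylmethyl)magnesium chloride | Cl[Mg]Cc1ccoc1 | intermediate
5 | ambliofuran, 3-[(3E,7E)-4,8,12-trimethyltrideca-3,7,11-trien-1-yl]furan | CC(C)=CCC/C(C)=C/CC/C(C)=C/CCc1ccoc1 | intermediate
6 | (2E,6E,10E)-13-(furan-3-yl)-2,6,10-trimethyltrideca-2,6,10-trien-1-ol | OC/C(C)=C/CC/C(C)=C/CC/C(C)=C/CCc1ccoc1 | intermediate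
7 | (2S,6E,10E)-13-(furan-3-yl)-2,6,10-trimethyltrideca-6,10-dien-1-ol | OC[C@@H](C)CCC/C(C)=C/CC/C(C)=C/CCc1ccoc1 | intermediate
8 | 3-[(3E,7E,12S)-13-bromo-4,8,12-trimethyltrideca-3,7-dien-1-yl]furan | BrC[C@@H](C)CCC/C(C)=C/CC/C(C)=C/CCc1ccoc1 | intermediate
9 | but-2-ynoic acid | CC#CC(=O)O | starting material
10 | N,O-dimethylhydroxylamine hydrochloride | CNOC.Cl | starting material
11 | 1-(but-2-ynoyl)imidazole | CC#CC(=O)n1ccnc1 | intermediate
12 | N-methoxy-N-methylbut-2-ynamide | CC#CC(=O)N(C)OC | intermediate
13 | [(2S,6E,10E)-13-(furan-3-yl)-2,6,10-trimethyltrideca-6,10-dien-1-yl]magnesium bromide | Br[Mg]C[C@@H](C)CCC/C(C)=C/CC/C(C)=C/CCc1ccoc1 | intermediate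
14 | (6S,10E,14E)-17-(furan-3-yl)-6,10,14-trimethylheptadeca-10,14-dien-2-yn-4-one | CC#CC(=O)C[C@@H](C)CCC/C(C)=C/CC/C(C)=C/CCc1ccoc1 | intermediate
15 | 4-nitrophenyl chloroformate | O=C(Cl)Oc1ccc(cc1)[N+](=O)[O-] | starting material
16 | lithium (4E,6S,10E,14E)-17-(furan-3-yl)-6,10,14-trimethylheptadeca-4,10,14-trien-2-yn-4-olate, chain cis to the propynyl group | CC#C/C(O[Li])=C\[C@@H](C)CCC/C(C)=C/CC/C(C)=C/CCc1ccoc1 | intermediate
17 | (4E,6S,10E,14E)-17-(furan-3-yl)-6,10,14-trimethylheptadeca-4,10,14-trien-2-yn-4-yl 4-nitrophenyl carbonate | CC#C/C(OC(=O)Oc1ccc(cc1)[N+](=O)[O-])=C\[C@@H](C)CCC/C(C)=C/CC/C(C)=C/CCc1ccoc1 | intermediate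
18 | (4E,6S,10E,14E)-17-(furan-3-yl)-6,10,14-trimethyl-3-oxoheptadeca-4,10,14-trien-4-yl 4-nitrophenyl carbonate | CCC(=O)/C(OC(=O)Oc1ccc(cc1)[N+](=O)[O-])=C\[C@@H](C)CCC/C(C)=C/CC/C(C)=C/CCc1ccoc1 | intermediate
19 | hexadecanoyl (palmitoyl) chloride | CCCCCCCCCCCCCCCC(=O)Cl | starting material
20 | lithium C3-enolate of 18 (enolate geometry at C3=C4 not defined, both isomers converge) | CC=C(O[Li])/C(OC(=O)Oc1ccc(cc1)[N+](=O)[O-])=C\[C@@H](C)CCC/C(C)=C/CC/C(C)=C/CCc1ccoc1 | intermediate
21 | lithium salt of (5E)-5-[(2S,6E,10E)-13-(furan-3-yl)-2,6,10-trimethyltrideca-6,10-dien-1-ylidene]-4-hydroxy-3-methylfuran-2(5H)-one | [Li]OC1=C(C)C(=O)O/C1=C/[C@@H](C)CCC/C(C)=C/CC/C(C)=C/CCc1ccoc1 | intermediate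
22 | (2E)-2-[(2S,6E,10E)-13-(furan-3-yl)-2,6,10-trimethyltrideca-6,10-dien-1-ylidene]-4-methyl-5-oxo-2,5-dihydrofuran-3-yl hexadecanoate | CCCCCCCCCCCCCCCC(=O)OC1=C(C)C(=O)O/C1=C/[C@@H](C)CCC/C(C)=C/CC/C(C)=C/CCc1ccoc1 | target

Total step count: 10
Longest linear sequence: 9 steps (steps 1–5 and 7–10; step 6 is a one-step side branch).

Steps most likely to fail

1. Step 9 (alkyne hydration). Hydration of the hindered internal alkyne may be slow, so that hydrolysis of the activated carbonate, water attack at C3 instead of C4, or gold- or acid-induced drift of the enol geometry competes. The fallback sets out from 17 and replaces hydration by anhydrous oxygen transfer. Gold(I)-catalysed oxidation with 8-methylquinoline N-oxide at rt would pass through the α-oxo gold carbene and a 1,2-hydride shift to give the vinyl ketone F1. Conjugate reduction of F1 with L-Selectride at −78 °C would generate the C3 enolate regiospecifically and without any base. The fallback comes back to the route at 20, which closes to 21 and is acylated as in step 10.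

2. Step 8 (E-selective enolisation and O-carbonation). The E(O)/Z(O) ratio may erode through proton exchange between enolate and unreacted ynone, the amide base may add to the ynone in conjugate fashion, or the enolate may be acylated on carbon. The fallback sets out from 14 and separates the geometry-setting and acylation events. Deprotonation with LiTMP in the presence of TMSCl (internal quench, THF, −78 °C) would trap each enolate molecule as it forms, giving the trimethylsilyl enol ether F2, whose (E)-isomer can be enriched on base-washed silica. MeLi (THF, 0 °C) would then regenerate the amine-free lithium enolate with retention. The fallback comes back to the route at 16, which is acylated with 15 to give 17.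

3. Step 10 (Dieckmann closure). The base may remove the γ-proton at C18 (loss of the stereocentre and of the alkene geometry), or attack the activated carbonate. The tetrahedral intermediate may also collapse by loss of the enol oxygen, which gives acyl transfer instead of ring closure and loses the geometry on reprotonation. The fallback sets out from 18 and replaces the strong base by a fluoride-triggered Claisen. Soft silylation (TMSOTf, Et3N, CH2Cl2, −78 °C) at the only unhindered α′-position would give the silyl dienol ether F3. Anhydrous fluoride (TBAT, THF, −40 °C) would unmask the enolate under non-basic conditions, and it should close at once onto the carbonate to give tetrabutylammonium tetronate F4. Acylation of F4 with 19 brings the fallback back to the route at 22.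

Further compounds
F1 | step 9 | (4E,6S,10E,14E)-17-(furan-3-yl)-6,10,14-trimethyl-3-oxoheptadeca-1,4,10,14-tetraen-4-yl 4-nitrophenyl carbonate | C=CC(=O)/C(OC(=O)Oc1ccc(cc1)[N+](=O)[O-])=C\[C@@H](C)CCC/C(C)=C/CC/C(C)=C/CCc1ccoc1
F2 | step 8 | {[(4E,6S,10E,14E)-17-(furan-3-yl)-6,10,14-trimethylheptadeca-4,10,14-trien-2-yn-4-yl]oxy}trimethylsilane | CC#C/C(O[Si](C)(C)C)=C\[C@@H](C)CCC/C(C)=C/CC/C(C)=C/CCc1ccoc1
F3 | step 10 | (4E,6S,10E,14E)-17-(furan-3-yl)-6,10,14-trimethyl-3-(trimethylsilyloxy)heptadeca-2,4,10,14-tetraen-4-yl 4-nitrophenyl carbonate | CC=C(O[Si](C)(C)C)/C(OC(=O)Oc1ccc(cc1)[N+](=O)[O-])=C\[C@@H](C)CCC/C(C)=C/CC/C(C)=C/CCc1ccoc1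
F4 | step 10 | tetrabutylammonium salt of (5E)-5-[(2S,6E,10E)-13-(furan-3-yl)-2,6,10-trimethyltrideca-6,10-dien-1-ylidene]-4-hydroxy-3-methylfuran-2(5H)-one | CCCC[N+](CCCC)(CCCC)CCCC.[O-]C1=C(C)C(=O)O/C1=C/[C@@H](C)CCC/C(C)=C/CC/C(C)=C/CCc1ccoc1
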